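**Retrosynthetic overview**
- The last step removes four benzyl ethers. Before that, the flavone C2–C1' bond is cut, giving 5,7-bis(benzyloxy)chromone with a bare C2–H and an 8-aryl-isoflavone arylboronate.
- Enabling feature: in ring C of the flavone half, C2 is both the β-carbon of the C4 enone and the α-carbon of the O1 enol ether, and C3 bears only H. An aryl–palladium species therefore delivers aryl to C2 and leaves by β-hydride elimination. The C2=C3 bond in ring C of the isoflavone half is blocked by its C3 anisyl group.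
- Boronate: biochanin A supplies isoflavone rings A, B and C intact. It is benzylated, iodinated at C8, coupled by Suzuki–Miyaura reaction to form the C8–C3' biaryl bond, and borylated at a latent C–Cl bond.
- Chromone: the flavone ring C is the only ring built. It is closed at O1–C2 from phloroacetophenone through an enaminone, before the union.

Key step: step 7

Assumption: the target has no stereocentre and its SMILES fixes no axial configuration, so the hindered C8–aryl axis is treated as stereochemically undefined (racemic if rotation is slow).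

**Step 1**
Reactants: 1 biochanin A (5,7-dihydroxy-3-(4-methoxyphenyl)-4H-chromen-4-one)
Product: 2 5,7-bis(benzyloxy)-3-(4-methoxyphenyl)-4H-chromen-4-one
Conditions: BnBr (3 equiv), K2CO3 (4 equiv), DMF, 70 °C
Reagents that add atoms: benzyl bromide, BrCc1ccccc1
Why: Williamson etherification, in which carbonate deprotonates the acidic 7-OH at once and, with excess benzyl bromide and heat, also the chelated 5-OH, while ring C tolerates this non-nucleophilic base.

**Step 2**
Reactants: 2 5,7-bis(benzyloxy)-3-(4-methoxyphenyl)-4H-chromen-4-one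
Product: 3 5,7-bis(benzyloxy)-8-iodo-3-(4-methoxyphenyl)-4H-chromen-4-one
Conditions: NIS (1.05 equiv), CF3CO2H (cat.), MeCN–CH2Cl2, 0 °C to rt
Reagents that add atoms: N-iodosuccinimide, O=C1CCC(=O)N1I
Why: Electrophilic aromatic iodination, in which ring A with three oxygen donors is the most electron-rich ring and, with O5 alkylated, C8 (para to O5, ortho to O7, one freely rotating neighbour) should react before C6, which lies between two benzyloxy groups.

**Step 3**
Reactants: 3 5,7-bis(benzyloxy)-8-iodo-3-(4-methoxyphenyl)-4H-chromen-4-one; 4 (5-chloro-2-methoxyphenyl)boronic acid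
Product: 5 5,7-bis(benzyloxy)-8-(5-chloro-2-methoxyphenyl)-3-(4-methoxyphenyl)-4H-chromen-4-one
Conditions: Pd(PPh3)4 (5 mol %), aq. Na2CO3, DME, 85 °C
Reagents that add atoms: none
Why: Suzuki–Miyaura coupling, in which Pd(PPh3)4 inserts into the C8–I bond but not into the electron-rich aryl C–Cl bond, so the chloride para to the methoxy group survives as a latent handle, and couplings of 8-iodoflavonoids with ortho-alkoxyarylboron reagents are well precedented.

**Step 4**
Reactants: 5 5,7-bis(benzyloxy)-8-(5-chloro-2-methoxyphenyl)-3-(4-methoxyphenyl)-4H-chromen-4-one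
Product: 6 5,7-bis(benzyloxy)-8-[2-methoxy-5-(4,4,5,5-tetramethyl-1,3,2-dioxaborolan-2-yl)phenyl]-3-(4-methoxyphenyl)-4H-chromen-4-one
Conditions: B2pin2 (1.5 equiv), Pd2(dba)3 (2 mol %), XPhos (8 mol %), KOAc (3 equiv), 1,4-dioxane, 100 °C
Reagents that add atoms: bis(pinacolato)diboron, CC1(C)OB(OC1(C)C)B1OC(C)(C)C(C)(C)O1
Why: Miyaura borylation, in which the bulky electron-rich phosphine lets zerovalent palladium insert into the deactivated C–Cl bond and the weak base KOAc avoids both biaryl homocoupling and opening of the pyranone ring.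

**Step 5**
Reactants: 7 2,4,6-trihydroxyacetophenone
Product: 8 1-[2,4-bis(benzyloxy)-6-hydroxyphenyl]ethanone
Conditions: BnBr (2.05 equiv), K2CO3 (2.2 equiv), DMF, rt to 50 °C
Reagents that add atoms: benzyl bromide, BrCc1ccccc1
Why: Williamson etherification with limited benzyl bromide, in which the para hydroxyl and one of the two equivalent ortho hydroxyls react and the remaining ortho hydroxyl, hydrogen-bonded to the acetyl C=O, is the least nucleophilic and stays free.

**Step 6**
Reactants: 8 1-[2,4-bis(benzyloxy)-6-hydroxyphenyl]ethanone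
Product: 10 5,7-bis(benzyloxy)-4H-chromen-4-one, via enaminone 9 (not isolated)
Conditions: Me2NCH(OMe)2 (3 equiv), toluene, 100 °C; concentrate; AcOH, 100 °C
Reagents that add atoms: N,N-dimethylformamide dimethyl acetal, COC(OC)N(C)C
Why: Enaminone route to 3-unsubstituted chromones, in which the acetyl CH3 condenses with the amide acetal to give the (E)-enaminone and, in hot acid, the free phenol adds to its β-carbon (6-endo addition–elimination) and expels dimethylamine, closing ring C at O1–C2.

**Step 7**
Reactants: 6 5,7-bis(benzyloxy)-8-[2-methoxy-5-(4,4,5,5-tetramethyl-1,3,2-dioxaborolan-2-yl)phenyl]-3-(4-methoxyphenyl)-4H-chromen-4-one; 10 5,7-bis(benzyloxy)-4H-chromen-4-one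
Product: 11 5,7-bis(benzyloxy)-8-{5-[5,7-bis(benzyloxy)-4-oxo-4H-chromen-2-yl]-2-methoxyphenyl}-3-(4-methoxyphenyl)-4H-chromen-4-one
Conditions: Pd(OAc)2 (10 mol %), 1,10-phenanthroline (12 mol %), O2 (1 atm), DMF, 90 °C; 10 in excess (2 equiv), 6 added slowly
Reagents that add atoms: none
Why: Boronate 6 transmetalates to phenanthroline-ligated divalent palladium, the aryl–palladium species adds syn across C2=C3 of 10 with aryl on C2 and palladium on C3, the C-bound palladium enolate equilibrates through its O-bound form so that palladium comes syn to H-2, β-hydride elimination releases flavone 11, and O2 returns zerovalent palladium to the divalent state. The closest known reaction type is the oxidative boron-Heck arylation of chromones and coumarins with arylboron reagents under O2, which gives flavones and 4-arylcoumarins. No ring is closed and no stereocentre is formed, and the C8–aryl axis is already present in 6. Regioselectivity for C2 over C3 follows from the matched polarisation of C2 as enone β-carbon and enol-ether α-carbon, and the chelating N,N-ligand disfavours the competing electrophilic palladation at nucleophilic C3. Selectivity between the two pyranone rings rests on the C3 anisyl group of 6, which makes its own C2=C3 bond trisubstituted and would force palladium onto a fully substituted carbon, while excess 10 and slow addition of 6 hold down homocoupling and oxidation of the boronate. The step joins both halves at the final oxidation level, completes the carbon skeleton and needs no handle on the chromone.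

**Step 8**
Reactants: 11 5,7-bis(benzyloxy)-8-{5-[5,7-bis(benzyloxy)-4-oxo-4H-chromen-2-yl]-2-methoxyphenyl}-3-(4-methoxyphenyl)-4H-chromen-4-one
Product: 12 8-[5-(5,7-dihydroxy-4-oxo-4H-chromen-2-yl)-2-methoxyphenyl]-5,7-dihydroxy-3-(4-methoxyphenyl)-4H-chromen-4-one (target)
Conditions: H2 (1 atm), 10% Pd/C, THF–MeOH, rt
Reagents that add atoms: none
Why: Catalytic hydrogenolysis of the four O-benzyl groups, in which the aryl methyl ethers are inert and the vinylogous-ester C2=C3 bonds of both pyranones are reduced far more slowly than benzylic C–O bonds are cleaved, so stopping after four equivalents of hydrogen should give the target.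

**Compound list**
1 | biochanin A | COc1ccc(-c2coc3cc(O)cc(O)c3c2=O)cc1 | starting material
2 | 5,7-bis(benzyloxy)-3-(4-methoxyphenyl)-4H-chromen-4-one | COc1ccc(-c2coc3cc(OCc4ccccc4)cc(OCc4ccccc4)c3c2=O)cc1 | intermediate
3 | 5,7-bis(benzyloxy)-8-iodo-3-(4-methoxyphenyl)-4H-chromen-4-one | COc1ccc(-c2coc3c(I)c(OCc4ccccc4)cc(OCc4ccccc4)c3c2=O)cc1 | intermediate
4 | (5-chloro-2-methoxyphenyl)boronic acid | COc1ccc(Cl)cc1B(O)O | starting material
5 | 5,7-bis(benzyloxy)-8-(5-chloro-2-methoxyphenyl)-3-(4-methoxyphenyl)-4H-chromen-4-one | COc1ccc(-c2coc3c(-c4cc(Cl)ccc4OC)c(OCc4ccccc4)cc(OCc4ccccc4)c3c2=O)cc1 | intermediate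
6 | 5,7-bis(benzyloxy)-8-[2-methoxy-5-(4,4,5,5-tetramethyl-1,3,2-dioxaborolan-2-yl)phenyl]-3-(4-methoxyphenyl)-4H-chromen-4-one | COc1ccc(-c2coc3c(-c4cc(B5OC(C)(C)C(C)(C)O5)ccc4OC)c(OCc4ccccc4)cc(OCc4ccccc4)c3c2=O)cc1 | intermediate
7 | 2,4,6-trihydroxyacetophenone | CC(=O)c1c(O)cc(O)cc1O | starting material
8 | 1-[2,4-bis(benzyloxy)-6-hydroxyphenyl]ethanone | CC(=O)c1c(O)cc(OCc2ccccc2)cc1OCc1ccccc1 | intermediate
9 | (E)-1-[2,4-bis(benzyloxy)-6-hydroxyphenyl]-3-(dimethylamino)prop-2-en-1-one | CN(C)/C=C/C(=O)c1c(O)cc(OCc2ccccc2)cc1OCc1ccccc1 | intermediate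
10 | 5,7-bis(benzyloxy)-4H-chromen-4-one | O=c1ccoc2cc(OCc3ccccc3)cc(OCc3ccccc3)c12 | intermediate
11 | 5,7-bis(benzyloxy)-8-{5-[5,7-bis(benzyloxy)-4-oxo-4H-chromen-2-yl]-2-methoxyphenyl}-3-(4-methoxyphenyl)-4H-chromen-4-one | COc1ccc(-c2coc3c(-c4cc(-c5cc(=O)c6c(OCc7ccccc7)cc(OCc7ccccc7)cc6o5)ccc4OC)c(OCc4ccccc4)cc(OCc4ccccc4)c3c2=O)cc1 | intermediate
12 | 8-[5-(5,7-dihydroxy-4-oxo-4H-chromen-2-yl)-2-methoxyphenyl]-5,7-dihydroxy-3-(4-methoxyphenyl)-4H-chromen-4-one | COc1ccc(-c2coc3c(-c4cc(-c5cc(=O)c6c(O)cc(O)cc6o5)ccc4OC)c(O)cc(O)c3c2=O)cc1 | target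

Total step count: 8
Longest linear sequence: 6 steps (steps 1, 2, 3, 4, 7 and 8)

**Steps most likely to fail**

**Step 7.**
- Risk: insertion into the electron-rich, doubly alkoxylated enone may be slow. Protodeboronation, oxidative homocoupling or oxidation of the boronate could then outrun the coupling. Protonolysis of the palladium enolate could also stop the sequence one oxidation level too low.
- Fallback (sets out from 6 and 10, returns at 11): bond formation and oxidation are separated. A redox-neutral conjugate addition uses Pd(OCOCF3)2 and 2,2'-bipyridine in aqueous AcOH–THF at 60 °C. It deliberately ends by protonolysis and should give racemic 5,7-bis(benzyloxy)-8-{5-[5,7-bis(benzyloxy)-4-oxochroman-2-yl]-2-methoxyphenyl}-3-(4-methoxyphenyl)-4H-chromen-4-one F1. Dehydrogenation of this flavanone with DDQ in refluxing 1,4-dioxane then gives 11.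

**Step 2.**
- Risk: poor site selectivity between C8 and C6, or a second iodination.
- Fallback (sets out from 8, returns at 5, bypassing 3): the position is fixed before ring C exists.
  - Iodination with NIS and catalytic CF3CO2H in MeCN goes ortho to the free phenol and should give 1-[4,6-bis(benzyloxy)-2-hydroxy-3-iodophenyl]ethanone F2.
  - Suzuki–Miyaura coupling with 4 (Pd(PPh3)4, aq. Na2CO3, DME) gives 1-[4,6-bis(benzyloxy)-3-(5-chloro-2-methoxyphenyl)-2-hydroxyphenyl]ethanone F3.
  - DMF dimethyl acetal gives (E)-1-[4,6-bis(benzyloxy)-3-(5-chloro-2-methoxyphenyl)-2-hydroxyphenyl]-3-(dimethylamino)prop-2-en-1-one F4.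
  - Iodine in CHCl3 triggers iodocyclisation to 5,7-bis(benzyloxy)-8-(5-chloro-2-methoxyphenyl)-3-iodo-4H-chromen-4-one F5.
  - Iodide-selective Suzuki–Miyaura coupling with (4-methoxyphenyl)boronic acid delivers 5.

**Step 3.**
- Risk: oxidative addition and transmetalation at the doubly flanked C8–I bond may be slow. Protodeboronation of the ortho-methoxy boronic acid and hydrodeiodination could then take over.
- Fallback (sets out from 3, returns at 5): the polarity of the coupling is reversed. Miyaura borylation (Pd(dppf)Cl2, B2pin2, KOAc, 1,4-dioxane, 90 °C) should give 5,7-bis(benzyloxy)-3-(4-methoxyphenyl)-8-(4,4,5,5-tetramethyl-1,3,2-dioxaborolan-2-yl)-4H-chromen-4-one F6. This is coupled with the unhindered, reactive electrophile 4-chloro-2-iodoanisole (Pd(PPh3)4, aq. Na2CO3, DME, 85 °C).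

**Further compounds**
F1 | step 7 | rac-5,7-bis(benzyloxy)-8-{5-[5,7-bis(benzyloxy)-4-oxochroman-2-yl]-2-methoxyphenyl}-3-(4-methoxyphenyl)-4H-chromen-4-one | COc1ccc(-c2coc3c(-c4cc(C5CC(=O)c6c(OCc7ccccc7)cc(OCc7ccccc7)cc6O5)ccc4OC)c(OCc4ccccc4)cc(OCc4ccccc4)c3c2=O)cc1
F2 | step 2 | 1-[4,6-bis(benzyloxy)-2-hydroxy-3-iodophenyl]ethanone | CC(=O)c1c(O)c(I)c(OCc2ccccc2)cc1OCc1ccccc1
F3 | step 2 | 1-[4,6-bis(benzyloxy)-3-(5-chloro-2-methoxyphenyl)-2-hydroxyphenyl]ethanone | CC(=O)c1c(O)c(-c2cc(Cl)ccc2OC)c(OCc2ccccc2)cc1OCc1ccccc1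
F4 | step 2 | (E)-1-[4,6-bis(benzyloxy)-3-(5-chloro-2-methoxyphenyl)-2-hydroxyphenyl]-3-(dimethylamino)prop-2-en-1-one | CN(C)/C=C/C(=O)c1c(O)c(-c2cc(Cl)ccc2OC)c(OCc2ccccc2)cc1OCc1ccccc1
F5 | step 2 | 5,7-bis(benzyloxy)-8-(5-chloro-2-methoxyphenyl)-3-iodo-4H-chromen-4-one | O=c1c(I)coc2c(-c3cc(Cl)ccc3OC)c(OCc3ccccc3)cc(OCc3ccccc3)c12
F6 | step 3 | 5,7-bis(benzyloxy)-3-(4-methoxyphenyl)-8-(4,4,5,5-tetramethyl-1,3,2-dioxaborolan-2-yl)-4H-chromen-4-one | COc1ccc(-c2coc3c(B4OC(C)(C)C(C)(C)O4)c(OCc4ccccc4)cc(OCc4ccccc4)c3c2=O)cc1
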